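## Retrosynthetic overview
1. Remove the two acyl groups. The tertiary angelate and the secondary acetate go on last, onto a 3,4-dihydroxy lactone. Its C3 carbinol comes from an α-methylene lactone by conjugate hydride addition followed by enolate oxidation.
2. Key step: both rings come from one acyclic bromohydrin ester acetal in one flask. Acid closes the γ-lactone first and frees the aldehyde, then indium closes the cyclohexane (C3a–C4 bond) onto the lactone.
3. The acyclic precursor comes from a C6-side aldehyde and a four-carbon dibromo acrylate linchpin. One carbon of the linchpin is bonded in turn to both former carbonyl carbons.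
4. The vicinal quaternary/tertiary pair (methyl and vinyl next to isopropenyl) comes from an enantioselective boron-enolate Ireland–Claisen rearrangement of an (E)-allyl senecioate.
5. Starting materials: 4,4-dimethoxybutan-2-one, triethyl phosphonoacetate, senecioyl chloride, methyl 2-(bromomethyl)acrylate, angelic acid.

Assumption: the (S,S)-diazaborolidine controller is taken to give the (2R,3R)-acid of step 4; if the sense of induction is the opposite, its equally available (R,R)-antipode is used and nothing else changes.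

Note on locants: bicyclic compounds carry 1-benzofuran-2-one locants (O1, C2, C3, C3a, C4 to C7, C7a).

## Route

Step 1
Reactants: 1 4,4-dimethoxybutan-2-one; 2 triethyl phosphonoacetate
Product: 3 ethyl (2E)-5,5-dimethoxy-3-methylpent-2-enoate
Conditions: NaH, THF, 0 °C to rt; minor Z isomer removed by chromatography
Reagents that add atoms: none
Why: Horner–Wadsworth–Emmons olefination of the methyl ketone puts the ester trans to the larger CH2CH(OMe)2 group (E favoured), and the weakly basic phosphonate anion does not eliminate methanol from the acetal.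

Step 2
Reactants: 3 ethyl (2E)-5,5-dimethoxy-3-methylpent-2-enoate
Product: 4 (2E)-5,5-dimethoxy-3-methylpent-2-en-1-ol
Conditions: i-Bu2AlH (2.2 equiv), CH2Cl2, −78 °C; aq. potassium sodium tartrate
Reagents that add atoms: none
Why: 1,2-Reduction of the enoate with i-Bu2AlH gives the allylic alcohol and leaves the acetal and the alkene geometry untouched.

Step 3
Reactants: 4 (2E)-5,5-dimethoxy-3-methylpent-2-en-1-ol; 5 3-methylbut-2-enoyl chloride
Product: 6 (2E)-5,5-dimethoxy-3-methylpent-2-en-1-yl 3-methylbut-2-enoate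
Conditions: pyridine, CH2Cl2, 0 °C
Reagents that add atoms: none
Why: This is a simple O-acylation (nucleophilic acyl substitution), and pyridine is too weak a base to send the acid chloride through the vinylketene, so the conjugated ester is obtained cleanly.

Step 4
Reactants: 6 (2E)-5,5-dimethoxy-3-methylpent-2-en-1-yl 3-methylbut-2-enoate
Product: 8 (2R,3R)-3-ethenyl-5,5-dimethoxy-3-methyl-2-(prop-1-en-2-yl)pentanoic acid, via boron ketene acetal 7 (not isolated)
Conditions: (4S,5S)-2-bromo-4,5-diphenyl-1,3-bis{[3,5-bis(trifluoromethyl)phenyl]sulfonyl}-1,3,2-diazaborolidine (1.3 equiv), Et3N, toluene–hexane, −78 °C, then −20 to 4 °C, 3 d; H2O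
Reagents that add atoms: none
Why: In this enantioselective boron-enolate Ireland–Claisen rearrangement the s-trans boron-complexed senecioate is γ-deprotonated to the E(O)-dienolate (isopropenyl cis to the allyloxy oxygen), a chair transition state on the (E)-alkene gives the anti pair (isopropenyl trans to vinyl), and the C2-symmetric controller selects the face, which sets C2 and C3 together.

Step 5
Reactants: 8 (2R,3R)-3-ethenyl-5,5-dimethoxy-3-methyl-2-(prop-1-en-2-yl)pentanoic acid
Product: 10 (2R,3R)-3-ethenyl-5,5-dimethoxy-3-methyl-2-(prop-1-en-2-yl)pentanal, via acyl imidazolide 9 (not isolated)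
Conditions: 1,1'-carbonyldiimidazole, CH2Cl2, rt, 1 h; then i-Bu2AlH, −78 °C; aq. potassium sodium tartrate; used at once, kept below 30 °C
Reagents that add atoms: none
Why: Partial reduction of an N-acylimidazole stops at the tetrahedral aluminate, which collapses to the aldehyde only on work-up, and the cold non-basic medium avoids epimerisation, conjugation of the β,γ-alkene and Cope rearrangement of the 1,5-diene.

Step 6
Reactants: 11 methyl 2-(bromomethyl)prop-2-enoate
Product: 13 methyl 3-bromo-2-(bromomethyl)prop-2-enoate, via tribromo ester 12 (not isolated)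
Conditions: Br2, CH2Cl2, rt; then Et3N (1.0 equiv, slow addition), Et2O, 0 °C
Reagents that add atoms: bromine BrBr
Why: Bromine addition followed by E2 dehydrobromination works because the two CH2Br groups of 12 are equivalent, so only one constitution can form, and its E/Z ratio is irrelevant later.

Step 7
Reactants: 10 (2R,3R)-3-ethenyl-5,5-dimethoxy-3-methyl-2-(prop-1-en-2-yl)pentanal; 13 methyl 3-bromo-2-(bromomethyl)prop-2-enoate
Product: 14 methyl (4S,5R,6R)-3-bromo-6-ethenyl-4-hydroxy-8,8-dimethoxy-6-methyl-2-methylidene-5-(prop-1-en-2-yl)octanoate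
Conditions: 13 (1.5 equiv), Zn dust (1.3 equiv), THF–sat. aq. NH4Cl (1:1), 0 °C, 30 min
Reagents that add atoms: none
Why: In this aqueous Barbier allylation the primary allylzinc reacts through its γ-carbon (the CHBr carbon), Felkin–Anh addition anti to the quaternary carbon sets the 4S carbinol (later O trans to isopropenyl), the C3 bromide epimers converge later, and zinc is kept below the amount of 13 so that the secondary allylic bromide and the acetal survive.

Step 8
Reactants: 14 methyl (4S,5R,6R)-3-bromo-6-ethenyl-4-hydroxy-8,8-dimethoxy-6-methyl-2-methylidene-5-(prop-1-en-2-yl)octanoate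
Product: 17 (3aR,4S,6R,7R,7aS)-6-ethenyl-4-hydroxy-6-methyl-3-methylidene-7-(prop-1-en-2-yl)hexahydro-1-benzofuran-2(3H)-one, via bromolactone aldehyde 15 (not isolated), via allylindium dibromide 16 (not isolated)
Conditions: 0.5 M aq. HCl–THF (1:2), 35 °C, 3 h; then indium powder (1.5 equiv), 20 °C, 8 h, same flask
Reagents that add atoms: water O
Why: Proposed new method: acid first lactonises the γ-hydroxy ester (lactone ring) and hydrolyses the acetal to give 15, indium metal then inserts into the allylic C–Br bond, and the allylindium 16 (metal on the exocyclic CH2 after a 1,3-shift, C3a nucleophilic) adds to the tethered aldehyde to close the cyclohexane; the three-atom tether on C7a can only reach the butenolide face it occupies, which gives the cis ring fusion (3aR), and a chair Zimmerman–Traxler transition state with the ring-locked E-type allylindium and the aldehyde chain equatorial places the C4–OH trans to C3 (4S); the closest known reaction types are the aqueous Barbier lactone synthesis with 2-(bromomethyl)acrylates and the intermolecular zinc or indium Barbier additions of 3-(bromomethyl)furan-2(5H)-ones to aldehydes.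

Step 9
Reactants: 17 (3aR,4S,6R,7R,7aS)-6-ethenyl-4-hydroxy-6-methyl-3-methylidene-7-(prop-1-en-2-yl)hexahydro-1-benzofuran-2(3H)-one
Product: 19 (3S,3aR,4S,6R,7R,7aS)-6-ethenyl-3,4-dihydroxy-3,6-dimethyl-7-(prop-1-en-2-yl)hexahydro-1-benzofuran-2(3H)-one, via dilithium alkoxide enolate 18 (not isolated)
Conditions: 17 added to Li[HB(s-Bu)3] (2.3 equiv), THF, −78 °C; then 2-(benzenesulfonyl)-3-phenyloxaziridine (3 equiv), −78 to −40 °C; H2O
Reagents that add atoms: 2-(benzenesulfonyl)-3-phenyloxaziridine O=S(=O)(N1OC1c1ccccc1)c1ccccc1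
Why: Conjugate hydride addition to the exocyclic methylene spares the isolated alkenes, creates the C3 methyl and gives the lactone enolate regiospecifically, and Davis oxidation from the convex face (the face of H-3a and H-7a) sets 3S.

Step 10
Reactants: 19 (3S,3aR,4S,6R,7R,7aS)-6-ethenyl-3,4-dihydroxy-3,6-dimethyl-7-(prop-1-en-2-yl)hexahydro-1-benzofuran-2(3H)-one
Product: 20 (3S,3aR,4S,6R,7R,7aS)-6-ethenyl-3-hydroxy-3,6-dimethyl-2-oxo-7-(prop-1-en-2-yl)octahydro-1-benzofuran-4-yl acetate
Conditions: Ac2O (1.5 equiv), pyridine, rt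
Reagents that add atoms: acetic anhydride CC(=O)OC(C)=O
Why: The acylation is chemoselective because, without a nucleophilic catalyst, only the secondary C4 alcohol reacts while the tertiary α-hydroxy lactone stays free.

Step 11
Reactants: 20 (3S,3aR,4S,6R,7R,7aS)-6-ethenyl-3-hydroxy-3,6-dimethyl-2-oxo-7-(prop-1-en-2-yl)octahydro-1-benzofuran-4-yl acetate; 21 angelic acid
Product: 24 (3S,3aR,4S,6R,7R,7aS)-4-acetoxy-6-ethenyl-3,6-dimethyl-2-oxo-7-(prop-1-en-2-yl)octahydro-1-benzofuran-3-yl (2Z)-2-methylbut-2-enoate, via mixed anhydride 22 (not isolated), via lithium alkoxide 23 (not isolated)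
Conditions: 21, 2,4,6-trichlorobenzoyl chloride, Et3N, toluene, rt; 20, LiN(SiMe3)2 (1.05 equiv), THF, −78 °C; the two solutions combined, −78 to 0 °C
Reagents that add atoms: none
Why: The lithium alkoxide is acylated by a Yamaguchi-type mixed anhydride at the less hindered angeloyl carbonyl, and because no nucleophilic catalyst is present the addition–elimination path that turns angelate into tiglate is closed, so the Z geometry is kept.

## Compound list
1 | 4,4-dimethoxybutan-2-one | CC(=O)CC(OC)OC | starting material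
2 | triethyl phosphonoacetate | CCOC(=O)CP(=O)(OCC)OCC | starting material
3 | ethyl (2E)-5,5-dimethoxy-3-methylpent-2-enoate | CCOC(=O)/C=C(\C)CC(OC)OC | intermediate
4 | (2E)-5,5-dimethoxy-3-methylpent-2-en-1-ol | OC/C=C(\C)CC(OC)OC | intermediate
5 | 3-methylbut-2-enoyl chloride (senecioyl chloride) | CC(C)=CC(=O)Cl | starting material
6 | (2E)-5,5-dimethoxy-3-methylpent-2-en-1-yl 3-methylbut-2-enoate | CC(C)=CC(=O)OC/C=C(\C)CC(OC)OC | intermediate
7 | boron ketene acetal of 6 (E(O)-dienolate on the (S,S)-diazaborolidine) | C=C(C)/C=C(\OC/C=C(\C)CC(OC)OC)OB1N(S(=O)(=O)c2cc(cc(c2)C(F)(F)F)C(F)(F)F)[C@@H](c2ccccc2)[C@H](c2ccccc2)N1S(=O)(=O)c1cc(cc(c1)C(F)(F)F)C(F)(F)F | intermediate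
8 | (2R,3R)-3-ethenyl-5,5-dimethoxy-3-methyl-2-(prop-1-en-2-yl)pentanoic acid | C=C[C@@](C)(CC(OC)OC)[C@@H](C(C)=C)C(=O)O | intermediate
9 | N-acylimidazole of 8 | C=C[C@@](C)(CC(OC)OC)[C@@H](C(C)=C)C(=O)n1ccnc1 | intermediate
10 | (2R,3R)-3-ethenyl-5,5-dimethoxy-3-methyl-2-(prop-1-en-2-yl)pentanal | C=C[C@@](C)(CC(OC)OC)[C@@H](C(C)=C)C=O | intermediate
11 | methyl 2-(bromomethyl)prop-2-enoate | C=C(CBr)C(=O)OC | starting material
12 | methyl 2,3-dibromo-2-(bromomethyl)propanoate | COC(=O)C(Br)(CBr)CBr | intermediate
13 | methyl 3-bromo-2-(bromomethyl)prop-2-enoate (E/Z mixture, geometry irrelevant) | COC(=O)C(CBr)=CBr | intermediate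
14 | methyl (4S,5R,6R)-3-bromo-6-ethenyl-4-hydroxy-8,8-dimethoxy-6-methyl-2-methylidene-5-(prop-1-en-2-yl)octanoate (both C3 epimers) | C=C[C@@](C)(CC(OC)OC)[C@@H](C(C)=C)[C@H](O)C(Br)C(=C)C(=O)OC | intermediate
15 | (3R,4R)-4-[(2S)-3-bromo-4-methylidene-5-oxooxolan-2-yl]-3-ethenyl-3,5-dimethylhex-5-enal | C=C[C@@](C)(CC=O)[C@@H](C(C)=C)[C@@H]1OC(=O)C(=C)C1Br | intermediate
16 | allylindium dibromide from 15 (trivalent indium on the exocyclic CH2 of the butenolide) | C=C[C@@](C)(CC=O)[C@@H](C(C)=C)[C@@H]1OC(=O)C(C[In](Br)Br)=C1 | intermediate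
17 | (3aR,4S,6R,7R,7aS)-6-ethenyl-4-hydroxy-6-methyl-3-methylidene-7-(prop-1-en-2-yl)hexahydro-1-benzofuran-2(3H)-one | C=C[C@@]1(C)C[C@H](O)[C@@H]2[C@@H](OC(=O)C2=C)[C@@H]1C(=C)C | intermediate
18 | dilithium C4-alkoxide / lactone enolate from 17 | C=C[C@@]1(C)C[C@H]([O-])[C@@H]2[C@@H](OC([O-])=C2C)[C@@H]1C(=C)C.[Li+].[Li+] | intermediate
19 | (3S,3aR,4S,6R,7R,7aS)-6-ethenyl-3,4-dihydroxy-3,6-dimethyl-7-(prop-1-en-2-yl)hexahydro-1-benzofuran-2(3H)-one | C=C[C@@]1(C)C[C@H](O)[C@@H]2[C@@H](OC(=O)[C@@]2(C)O)[C@@H]1C(=C)C | intermediate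
20 | (3S,3aR,4S,6R,7R,7aS)-6-ethenyl-3-hydroxy-3,6-dimethyl-2-oxo-7-(prop-1-en-2-yl)octahydro-1-benzofuran-4-yl acetate | C=C[C@@]1(C)C[C@H](OC(C)=O)[C@@H]2[C@@H](OC(=O)[C@@]2(C)O)[C@@H]1C(=C)C | intermediate
21 | angelic acid, (2Z)-2-methylbut-2-enoic acid | C/C=C(/C)C(=O)O | starting material
22 | angelic 2,4,6-trichlorobenzoic anhydride | C/C=C(/C)C(=O)OC(=O)c1c(Cl)cc(Cl)cc1Cl | intermediate
23 | lithium C3-alkoxide of 20 | C=C[C@@]1(C)C[C@H](OC(C)=O)[C@@H]2[C@@H](OC(=O)[C@@]2(C)[O-])[C@@H]1C(=C)C.[Li+] | intermediate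
24 | CNP0140071.1, (3S,3aR,4S,6R,7R,7aS)-4-acetoxy-6-ethenyl-3,6-dimethyl-2-oxo-7-(prop-1-en-2-yl)octahydro-1-benzofuran-3-yl (2Z)-2-methylbut-2-enoate | C=C[C@@]1(C)C[C@H](OC(C)=O)[C@@H]2[C@@H](OC(=O)[C@@]2(C)OC(=O)/C(C)=C\C)[C@@H]1C(=C)C | target

## Step count and risks
Total step count: 11.
Longest linear sequence: 10 (steps 1 to 5 and 7 to 11; step 6 is a side branch).

**Step 8 (most likely to fail).**
- The allylindium may be protonated, or the freed aldehyde may undergo an ene reaction with the isopropenyl group.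
- The Zimmerman–Traxler preference for an equatorial aldehyde chain requires a tether conformer with axial vinyl and isopropenyl groups, so the C4 epimer may dominate.
- Fallback: C4 is set by hydroxyl-directed hydride delivery instead of in the C–C bond formation. It sets out from 14 and returns at 19. The step is run as written and gives the C4 epimer of the methylene lactone F1. This is taken through the conditions of step 9 to the C4-epimeric diol F2. Dess–Martin periodinane oxidises only the secondary alcohol to the 3-hydroxy-4-ketone F3. Me4NBH(OAc)3 in MeCN–AcOH at −20 °C binds the tertiary C3–OH and delivers hydride to the ketone face syn to C3, giving the diol 19 whatever the closure selectivity was.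

**Step 11.**
- The tertiary α-hydroxy lactone is hindered.
- The alkoxide may take the neighbouring acetyl group.
- Forcing conditions risk isomerising the angelate to the tiglate.
- Fallback: the Z-alkene is built on the ester instead of transferring it. It sets out from 20 and returns at 24. The alkoxide is acylated with the small 2-[bis(2,2,2-trifluoroethoxy)phosphoryl]propanoyl chloride to give the phosphonopropanoate F4. A Still–Gennari olefination with acetaldehyde (KN(SiMe3)2, 18-crown-6, THF, −78 °C) then gives 24.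

**Step 4.**
- The Lewis-acidic B–Br reagent may open the dimethyl acetal.
- The level of induction is untested for this dienolate.

Further compounds
F1 | step 8 | C4 epimer (4R) of 17 | C=C[C@@]1(C)C[C@@H](O)[C@@H]2[C@@H](OC(=O)C2=C)[C@@H]1C(=C)C
F2 | step 8 | C4 epimer (4R) of 19 | C=C[C@@]1(C)C[C@@H](O)[C@@H]2[C@@H](OC(=O)[C@@]2(C)O)[C@@H]1C(=C)C
F3 | step 8 | (3S,3aR,6R,7R,7aS)-6-ethenyl-3-hydroxy-3,6-dimethyl-7-(prop-1-en-2-yl)tetrahydro-1-benzofuran-2,4(3H,5H)-dione | C=C[C@@]1(C)CC(=O)[C@@H]2[C@@H](OC(=O)[C@@]2(C)O)[C@@H]1C(=C)C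
F4 | step 11 | C3 ester of 20 with 2-[bis(2,2,2-trifluoroethoxy)phosphoryl]propanoic acid | C=C[C@@]1(C)C[C@H](OC(C)=O)[C@@H]2[C@@H](OC(=O)[C@@]2(C)OC(=O)C(C)P(=O)(OCC(F)(F)F)OCC(F)(F)F)[C@@H]1C(=C)C
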